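## The problem

Asterelin A 16 is an 18-membered macrocyclic bis(bibenzyl) in which ring A and ring B are fused through O5 into a dibenzofuran, C7 of ring B is tied to ring C by a CH2CH2 bridge, ring C to ring D by a diaryl ether, and the para position of ring D back to C1 of ring A by a second CH2CH2 bridge. The molecule has no stereocentre, so the task is one of regiochemistry and ring closure. Ring A is a 1,2,3,5-tetrasubstituted benzene with carbon at C1 and C9b and oxygen at C3 and C4a, a pattern that substitution of a preformed dibenzofuran cannot deliver, because electrophiles go to C2/C8 or C3/C7 and metalation goes to C4/C6. The macrocycle holds three stiff units (dibenzofuran, para-phenylene ring D, diaryl ether), so it must be closed at a flexible, easily formed bond under high dilution. The two phenols are electron-rich and are best carried as methyl ethers to the end, while esters, aryl ethers and an internal alkyne tolerate a step near 200 °C. The feature that opens the key step is that C4a–C4–C3–C2 of ring A, with oxygen on C4a and C3, is a masked C3–C4–C5–C6 unit of a pyridazine whose two nitrogens leave as N2. C9b and C1 are then the two carbons of an alkyne, and O5–C5a–C9a of ring B is a ready-made ortho-phenylene ether tether between diazine and alkyne.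

## Retrosynthesis

**Phenols and saturated bridge.** Target 16 is traced to its dimethyl ether 15 (two O–CH3 bonds cut last), and 15 to the macrocyclic stilbene 14 (two C–H bonds on the bridge). Methyl ethers are chosen because they survive every earlier step, including the thermal one, and fall together with BBr3. The forward steps only need to leave the diaryl ether and the dibenzofuran untouched.

**Macrocycle.** In 14 the C=C bond between the C7 arm and ring C is cut, giving the open dialdehyde 13. The neighbouring cuts are less attractive. The diaryl ether would need an activating group on ring C that must later be exchanged for OH. The ring A/ring D bridge is better made early, since the alkyne of the key step supplies it for free. Both ends of 13 carry the same function, which comes from the two ester groups of diester 11 by way of diol 12. The forward reaction is a reductive carbonyl coupling under high dilution.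

**Ring A and the furan (key disconnection).** In 11 the bonds C4a–C9b and C1–C2 are cut and N2 is added back across C4a and C2. This gives the 3-(2-alkynylphenoxy)-5-methoxypyridazine 9, with the bridged diaza adduct 10 as the intermediate. This removes two rings at once and turns the awkward ring A pattern into a commercial pyridazine plus an alkyne. Alternatives such as closing the furan by C–H arylation of a diaryl ether would leave the choice between two ortho positions of ring A open. The forward reaction must be regiospecific, which the tether guarantees, and must proceed although the diazine bears two donor groups.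

**Alkyne–arene bond.** In 9 the bond between the alkyne and C9a of ring B is cut, giving aryl iodide 8 and the terminal alkyne 5. The iodide sits para to an ester, which helps oxidative addition. Coupling after ether formation avoids a free ortho-alkynylphenol, which would cyclise to a benzofuran.

**Pyridazinyl ether.** In 8 the bond between pyridazine C3 and oxygen is cut, giving methyl 3-hydroxy-4-iodobenzoate 6 and 3-chloro-5-methoxypyridazine 7, both commercial. The forward reaction is a substitution at the chlorine-bearing carbon next to nitrogen.

**Ring C/D fragment.** Alkyne 5 is traced to the homopropargylic alcohol 4 (benzylic C–O replaced by C–H) and then to aldehyde 3 (the C–C bond between the benzylic carbon and the propargyl CH2 is cut). Aldehyde 3 comes from methyl isovanillate 1 and 4-fluorobenzaldehyde 2 by cutting the ring D C–O bond. The formyl group first activates the fluoride for substitution and then serves as the anchor for the three-carbon alkyne unit. Both follow-up steps tolerate the methyl ester.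

## Roads not taken

Alternative 1: Ring A is built by a Michael–Dieckmann annulation. The enolate of the lactone 6-bromobenzofuran-2(3H)-one A2 adds to the enone (E)-6-[4-(benzyloxy)phenyl]hex-3-en-2-one A3, forming C9b–C1. The methyl ketone enolate then attacks the lactone carbonyl, forming C4–C4a and giving the cyclohexane-1,3-dione A1.
- Merits: cheap anionic chemistry near room temperature, no pressure vessel, and each ring A substituent placed by the connectivity of the two partners. In mildness and scalability this road is better than the chosen one.
- Weak points: the dione A1 is two oxidation levels below an arene, so cyclodehydration to the furan, dehydrogenation and O-methylation must follow. Two stereocentres are made only to be destroyed. The enone A3 has acidic γ-hydrogens and the enolate of the lactone A2 can self-condense. The macrocycle is not addressed: the bromide of A1 must still be turned into the C7 arm and the diaryl ether must still be made.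
- Comparison: the chosen plan delivers ring A aromatic, with both arms at the right oxidation level, in one step. It pays with a 200 °C step.

Alternative 2: The macrocycle is closed at the ring C carbon–oxygen bond of the diaryl ether. Under K2CO3 in DMF at high dilution, the ring D phenoxide of the seco compound A5 displaces fluoride ortho to a nitro group on ring C and gives the macrocyclic nitro diaryl ether A4.
- Merits: nitro-activated macrocyclic etherification is one of the most dependable ring closures for strained diaryl ether macrocycles and needs no metal. As a ring closure it is probably more reliable than a McMurry coupling, and it needs no later hydrogenation.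
- Weak points: the nitro group of A4 must be exchanged for hydroxyl (reduction, diazotisation, hydrolysis), and the last of these is poor on an electron-rich arene. The seco compound A5 needs two separately built CH2CH2 bridges. The strategy says nothing about ring A, which is the harder problem.
- Comparison: the chosen plan sets against this a ring closure between two identical aldehydes that come directly from commercial esters, and a solution for ring A.

Alternative 3: Ring B, the furan and the macrocycle are formed together by a (2+2+2) cycloaddition. The triyne A7 carries an ethynyl ether and a silylalkyne on ring A and a remote terminal alkyne. With [Rh(cod)2]BF4/BINAP (a cationic monovalent rhodium catalyst) at high dilution it would form C5a–C9a, C6–C7 and C8–C9 and give the 9-trimethylsilyl dimethyl ether A6.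
- Merits: on paper this is the most step-economic road, with three rings in one operation and only desilylation and demethylation left. In that respect it beats the chosen plan.
- Weak points: ring A of the triyne A7 must already carry the full 1,2,3,5 pattern, so the central problem is only moved. Aryl ethynyl ethers are labile. The remote alkyne can insert in two orientations, and the long tether gives little bias, so the silyl group must steer alone. Oligomerisation competes with an 18-membered closure.
- Comparison: the chosen plan has tether-enforced regiochemistry in its key step and uses only stable, commercial building blocks.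

Key step: step 6

Assumption: the McMurry product 14 is drawn as the Z alkene, which the ring should favour; its geometry is of no consequence because step 10 saturates the double bond.

## Route

Step 1
Reactants: 1 methyl 3-hydroxy-4-methoxybenzoate (methyl isovanillate); 2 4-fluorobenzaldehyde
Product: 3 methyl 3-(4-formylphenoxy)-4-methoxybenzoate
Conditions: K2CO3, DMF, 130 °C
Reagents that add atoms: none
Why: Nucleophilic aromatic substitution; the para formyl group stabilises the Meisenheimer intermediate and fluoride is the best leaving group for this mechanism, so the phenoxide of 1 should give the diaryl ether cleanly.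

Step 2
Reactants: 3 methyl 3-(4-formylphenoxy)-4-methoxybenzoate
Product: 4 methyl 3-[4-(1-hydroxybut-3-yn-1-yl)phenoxy]-4-methoxybenzoate (racemic)
Conditions: propargyl bromide, Zn dust, THF/sat. aq NH4Cl, 0 °C to rt
Reagents that add atoms: propargyl bromide (3-bromoprop-1-yne), C#CCBr
Why: Barbier-type propargylation; the allenylzinc species adds to the aldehyde through its γ-carbon to give the homopropargylic alcohol, and organozinc reagents leave the methyl ester alone. The new carbinol centre is racemic and is removed in step 3.

Step 3
Reactants: 4 methyl 3-[4-(1-hydroxybut-3-yn-1-yl)phenoxy]-4-methoxybenzoate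
Product: 5 methyl 3-[4-(but-3-yn-1-yl)phenoxy]-4-methoxybenzoate
Conditions: Et3SiH (excess), TFA, CH2Cl2, 0 °C to rt
Reagents that add atoms: none
Why: Ionic hydrogenation; the para-aryloxy group stabilises the benzylic cation, which is trapped by hydride from the silane, while the ester and the terminal alkyne are not reduced without a metal catalyst.

Step 4
Reactants: 6 methyl 3-hydroxy-4-iodobenzoate; 7 3-chloro-5-methoxypyridazine
Product: 8 methyl 4-iodo-3-[(5-methoxypyridazin-3-yl)oxy]benzoate
Conditions: Cs2CO3, DMF, 110 °C
Reagents that add atoms: none
Why: Nucleophilic aromatic substitution at the chlorine-bearing carbon next to ring nitrogen; chloride is a far better leaving group than the methoxide at C5, and the aryl iodide is inert without a metal catalyst.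

Step 5
Reactants: 8 methyl 4-iodo-3-[(5-methoxypyridazin-3-yl)oxy]benzoate; 5 methyl 3-[4-(but-3-yn-1-yl)phenoxy]-4-methoxybenzoate
Product: 9 methyl 3-[(5-methoxypyridazin-3-yl)oxy]-4-(4-{4-[2-methoxy-5-(methoxycarbonyl)phenoxy]phenyl}but-1-yn-1-yl)benzoate
Conditions: PdCl2(PPh3)2 (cat.), CuI (cat.), Et3N, THF, 45 °C, degassed
Reagents that add atoms: none
Why: Sonogashira coupling; the iodide para to an ester undergoes fast oxidative addition to zerovalent palladium, and the mild amine base leaves the pyridazinyl ether and both esters intact.

Step 6
Reactants: 9 methyl 3-[(5-methoxypyridazin-3-yl)oxy]-4-(4-{4-[2-methoxy-5-(methoxycarbonyl)phenoxy]phenyl}but-1-yn-1-yl)benzoate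
Product: 11 methyl 3-methoxy-1-(2-{4-[2-methoxy-5-(methoxycarbonyl)phenoxy]phenyl}ethyl)dibenzo[b,d]furan-7-carboxylate, via bridged diaza cycloadduct 10 (not isolated)
Conditions: 1,2-dichlorobenzene (degassed, 0.02 M), sealed vessel, 200–220 °C
Reagents that add atoms: none
Why: Thermal intramolecular inverse-electron-demand Diels–Alder reaction of a 1,2-diazine with a tethered alkyne followed by cycloreversion, the known way from pyridazines with an alkyne on an oxygen or nitrogen tether to fused benzenes. The pyridazine reacts as the 4π component through C3 and C6 and the aryl alkyne as the 2π component, so that the alkyne carbon on ring B bonds to pyridazine C3 (the C4a–C9b bond) and the outer alkyne carbon to C6 (the C1–C2 bond), giving the 2,3-diazabicyclo[2.2.2]octatriene 10. The furan closes in the cycloaddition itself as the five-membered ring spanned by the O5–C5a–C9a tether, and ring A closes as the new six-membered carbocycle. Adduct 10 then loses N2 in a retro-(4+2) step that is irreversible and makes ring A aromatic, so that the two bridgehead stereocentres of 10 vanish and 11 has none. The selectivity needed is regiochemical, and the short, rigid ortho-phenylene tether allows only the orientation that puts the CH2CH2 arm on C1, while the methoxy group and the ring oxygen end on C3 and C4a because they sit on pyridazine C5 and C3. The two donor groups make the diazine a slow diene, so the step relies on intramolecularity, high temperature and dilution. The substrate carries only esters, aryl ethers and methylene groups so that nothing else reacts at this temperature.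

Step 7
Reactants: 11 methyl 3-methoxy-1-(2-{4-[2-methoxy-5-(methoxycarbonyl)phenoxy]phenyl}ethyl)dibenzo[b,d]furan-7-carboxylate
Product: 12 [1-(2-{4-[5-(hydroxymethyl)-2-methoxyphenoxy]phenyl}ethyl)-3-methoxydibenzo[b,d]furan-7-yl]methanol
Conditions: LiAlH4, THF, 0 °C to rt
Reagents that add atoms: none
Why: Hydride reduction of both aryl esters to the benzylic alcohols; aryl ethers and the dibenzofuran are inert to LiAlH4.

Step 8
Reactants: 12 [1-(2-{4-[5-(hydroxymethyl)-2-methoxyphenoxy]phenyl}ethyl)-3-methoxydibenzo[b,d]furan-7-yl]methanol
Product: 13 1-{2-[4-(5-formyl-2-methoxyphenoxy)phenyl]ethyl}-3-methoxydibenzo[b,d]furan-7-carbaldehyde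
Conditions: activated MnO2 (excess), CH2Cl2, rt
Reagents that add atoms: none
Why: Selective oxidation of benzylic alcohols by MnO2; it stops at the aldehyde and does not touch the bibenzyl CH2 groups.

Step 9
Reactants: 13 1-{2-[4-(5-formyl-2-methoxyphenoxy)phenyl]ethyl}-3-methoxydibenzo[b,d]furan-7-carbaldehyde
Product: 14 macrocyclic Z-stilbene (asterelin A dimethyl ether with a CH=CH bridge between dibenzofuran C7 and ring C)
Conditions: TiCl3(DME)1.5, Zn–Cu couple, DME, reflux; 13 added by syringe pump (final ca. 0.002 M)
Reagents that add atoms: none
Why: Intramolecular McMurry coupling; low-valent titanium joins the two aryl aldehydes through a titanium pinacolate that is deoxygenated to the alkene, and slow addition keeps the concentration of 13 low so that ring closure outruns oligomerisation.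

Step 10
Reactants: 14 macrocyclic Z-stilbene
Product: 15 asterelin A dimethyl ether (methoxy groups at dibenzofuran C3 and on ring C ortho to the diaryl ether oxygen)
Conditions: H2 (1 atm), Pd/C, EtOAc/MeOH, rt
Reagents that add atoms: none
Why: Heterogeneous hydrogenation of a stilbene double bond; at 1 atm the arenes, the diaryl ether and the dibenzofuran are not reduced.

Step 11
Reactants: 15 asterelin A dimethyl ether
Product: 16 asterelin A
Conditions: BBr3, CH2Cl2, −78 °C to rt; then H2O
Reagents that add atoms: none
Why: Lewis acid cleavage of aryl methyl ethers; bromide attacks only the methyl carbons, so the diaryl ether and the dibenzofuran C–O bonds, which offer no sp3 carbon, stay intact.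

## Compound list

1 | methyl 3-hydroxy-4-methoxybenzoate (methyl isovanillate) | COC(=O)c1ccc(OC)c(O)c1 | starting material
2 | 4-fluorobenzaldehyde | O=Cc1ccc(F)cc1 | starting material
3 | methyl 3-(4-formylphenoxy)-4-methoxybenzoate | COC(=O)c1ccc(OC)c(Oc2ccc(C=O)cc2)c1 | intermediate
4 | methyl 3-[4-(1-hydroxybut-3-yn-1-yl)phenoxy]-4-methoxybenzoate (racemic) | COC(=O)c1ccc(OC)c(Oc2ccc(C(O)CC#C)cc2)c1 | intermediate
5 | methyl 3-[4-(but-3-yn-1-yl)phenoxy]-4-methoxybenzoate | COC(=O)c1ccc(OC)c(Oc2ccc(CCC#C)cc2)c1 | intermediate
6 | methyl 3-hydroxy-4-iodobenzoate | COC(=O)c1ccc(I)c(O)c1 | starting material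
7 | 3-chloro-5-methoxypyridazine | COc1cnnc(Cl)c1 | starting material
8 | methyl 4-iodo-3-[(5-methoxypyridazin-3-yl)oxy]benzoate | COC(=O)c1ccc(I)c(Oc2cc(OC)cnn2)c1 | intermediate
9 | methyl 3-[(5-methoxypyridazin-3-yl)oxy]-4-(4-{4-[2-methoxy-5-(methoxycarbonyl)phenoxy]phenyl}but-1-yn-1-yl)benzoate | COc1cnnc(Oc2cc(C(=O)OC)ccc2C#CCCc2ccc(Oc3cc(C(=O)OC)ccc3OC)cc2)c1 | intermediate
10 | bridged diaza cycloadduct (2,3-diazabicyclo[2.2.2]octa-2,5,7-triene fused to the benzofuran ring; racemic, bridgeheads fixed by the bicycle; not isolated) | COC1=CC23N=NC1C(CCc1ccc(Oc4cc(C(=O)OC)ccc4OC)cc1)=C2c1ccc(C(=O)OC)cc1O3 | intermediate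
11 | methyl 3-methoxy-1-(2-{4-[2-methoxy-5-(methoxycarbonyl)phenoxy]phenyl}ethyl)dibenzo[b,d]furan-7-carboxylate | COc1cc(CCc2ccc(Oc3cc(C(=O)OC)ccc3OC)cc2)c2c(c1)oc1cc(C(=O)OC)ccc12 | intermediate
12 | [1-(2-{4-[5-(hydroxymethyl)-2-methoxyphenoxy]phenyl}ethyl)-3-methoxydibenzo[b,d]furan-7-yl]methanol | COc1cc(CCc2ccc(Oc3cc(CO)ccc3OC)cc2)c2c(c1)oc1cc(CO)ccc12 | intermediate
13 | 1-{2-[4-(5-formyl-2-methoxyphenoxy)phenyl]ethyl}-3-methoxydibenzo[b,d]furan-7-carbaldehyde | COc1cc(CCc2ccc(Oc3cc(C=O)ccc3OC)cc2)c2c(c1)oc1cc(C=O)ccc12 | intermediate
14 | macrocyclic Z-stilbene (didehydro asterelin A dimethyl ether, CH=CH between dibenzofuran C7 and ring C) | COc1cc2c3c(c1)oc1cc(ccc13)/C=C\c1ccc(OC)c(c1)Oc1ccc(cc1)CC2 | intermediate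
15 | asterelin A dimethyl ether | COc1cc2c3c(c1)oc1cc(ccc13)CCc1ccc(OC)c(c1)Oc1ccc(cc1)CC2 | intermediate
16 | asterelin A | Oc1cc2c3c(c1)oc1cc(ccc13)CCc1ccc(O)c(c1)Oc1ccc(cc1)CC2 | target

## Step count and risks

Total steps: 11. Longest linear sequence: 10 steps (steps 1, 2, 3 and 5 to 11, from 1 and 2).

**Key step (step 6).** The cycloaddition may be too slow for the substrate to survive. The methoxy and aryloxy groups raise the diazine LUMO and the ester para to the alkyne lowers the dienophile HOMO. At the temperature then needed, O-to-N migration of the methyl or aryl group on the diazine and cleavage of the heteroaryl ether can compete.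

The fallback changes the electronic pairing and the order of the redox steps. It sets out from 9. Both esters are reduced with LiBH4 in THF/MeOH to the diol {3-[(5-methoxypyridazin-3-yl)oxy]-4-(4-{4-[5-(hydroxymethyl)-2-methoxyphenoxy]phenyl}but-1-yn-1-yl)phenyl}methanol F1. This is silylated with TBSCl and imidazole to the bis(tert-butyldimethylsilyl) ether F2, whose aryl alkyne no longer carries an acceptor and is a better partner for the inverse-demand diene. Thermolysis of F2 under the conditions of step 6 should give the bis(silyl ether) of the dibenzofuran diol F3, and TBAF in THF returns the route at 12, so step 7 is no longer needed.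

**Step 4.** The iodophenoxide is hindered and electron-poor and the chloropyridazine is deactivated by its methoxy group. Substitution may therefore be slow enough for the phenoxide to demethylate the methoxypyridazine or to attack C5.

The fallback changes the leaving group and sets out from 7. NaSMe in DMF at room temperature gives 5-methoxy-3-(methylsulfanyl)pyridazine F4. Oxidation with KHSO5 (potassium peroxymonosulfate) in aqueous methanol gives 5-methoxy-3-(methylsulfonyl)pyridazine F5. Its sulfinate leaving group should allow substitution by 6 with Cs2CO3 well below 100 °C, and the route is rejoined at 8.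

**Step 3.** The benzylic cation may lose a proton to give the conjugated enyne, which can oligomerise. It may also alkylate an electron-rich arene, or the acid may add to the terminal alkyne before hydride transfer.

The fallback avoids the cation and sets out from 3. A Wittig reaction with (triphenylphosphoranylidene)acetaldehyde in toluene gives methyl 4-methoxy-3-{4-[(E)-3-oxoprop-1-en-1-yl]phenoxy}benzoate F6. Hydrogenation of the C=C bond over Pd/C in EtOAc gives methyl 4-methoxy-3-[4-(3-oxopropyl)phenoxy]benzoate F7. Ohira–Bestmann homologation (dimethyl (1-diazo-2-oxopropyl)phosphonate, K2CO3, MeOH) converts the aldehyde to the terminal alkyne and returns the route at 5.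

**Step 9.** Intermolecular coupling to oligomers, or arrest at the pinacol stage, may win over ring closure, because the ring being formed is strained by the dibenzofuran and the para-phenylene unit.

The fallback closes the same bond by metathesis and sets out from 13. Double methylenation with Ph3P=CH2 (from methyltriphenylphosphonium bromide and KOtBu in THF) gives the bis(styrene) 7-ethenyl-1-{2-[4-(5-ethenyl-2-methoxyphenoxy)phenyl]ethyl}-3-methoxydibenzo[b,d]furan F8. Ring-closing metathesis with the second-generation Grubbs catalyst in dilute refluxing CH2Cl2, with loss of ethene, returns the route at 14.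

## Further compounds

F1 | step 6 | {3-[(5-methoxypyridazin-3-yl)oxy]-4-(4-{4-[5-(hydroxymethyl)-2-methoxyphenoxy]phenyl}but-1-yn-1-yl)phenyl}methanol | COc1cnnc(Oc2cc(CO)ccc2C#CCCc2ccc(Oc3cc(CO)ccc3OC)cc2)c1
F2 | step 6 | bis(tert-butyldimethylsilyl) ether of F1 | COc1cnnc(Oc2cc(CO[Si](C)(C)C(C)(C)C)ccc2C#CCCc2ccc(Oc3cc(CO[Si](C)(C)C(C)(C)C)ccc3OC)cc2)c1
F3 | step 6 | bis(tert-butyldimethylsilyl) ether of diol 12 | COc1cc(CCc2ccc(Oc3cc(CO[Si](C)(C)C(C)(C)C)ccc3OC)cc2)c2c(c1)oc1cc(CO[Si](C)(C)C(C)(C)C)ccc12
F4 | step 4 | 5-methoxy-3-(methylsulfanyl)pyridazine | COc1cnnc(SC)c1
F5 | step 4 | 5-methoxy-3-(methylsulfonyl)pyridazine | COc1cnnc(S(C)(=O)=O)c1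
F6 | step 3 | methyl 4-methoxy-3-{4-[(E)-3-oxoprop-1-en-1-yl]phenoxy}benzoate | COC(=O)c1ccc(OC)c(Oc2ccc(/C=C/C=O)cc2)c1
F7 | step 3 | methyl 4-methoxy-3-[4-(3-oxopropyl)phenoxy]benzoate | COC(=O)c1ccc(OC)c(Oc2ccc(CCC=O)cc2)c1
F8 | step 9 | 7-ethenyl-1-{2-[4-(5-ethenyl-2-methoxyphenoxy)phenyl]ethyl}-3-methoxydibenzo[b,d]furan | COc1cc(CCc2ccc(Oc3cc(C=C)ccc3OC)cc2)c2c(c1)oc1cc(C=C)ccc12
A1 | alternative 1 | racemic trans-4-(4-bromo-2-hydroxyphenyl)-5-[2-(4-benzyloxyphenyl)ethyl]cyclohexane-1,3-dione | O=C1CC(=O)[C@@H](c2ccc(Br)cc2O)[C@H](CCc2ccc(OCc3ccccc3)cc2)C1
A2 | alternative 1 | 6-bromobenzofuran-2(3H)-one | O=C1Cc2ccc(Br)cc2O1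
A3 | alternative 1 | (E)-6-[4-(benzyloxy)phenyl]hex-3-en-2-one | CC(=O)/C=C/CCc1ccc(OCc2ccccc2)cc1
A4 | alternative 2 | macrocyclic nitro diaryl ether (nitro in place of the ring C hydroxyl, ring A methoxy) | COc1cc2c3c(c1)oc1cc(ccc13)CCc1ccc([N+](=O)[O-])c(c1)Oc1ccc(cc1)CC2
A5 | alternative 2 | 4-(2-{7-[2-(3-fluoro-4-nitrophenyl)ethyl]-3-methoxydibenzo[b,d]furan-1-yl}ethyl)phenol | COc1cc(CCc2ccc(O)cc2)c2c(c1)oc1cc(CCc3ccc([N+](=O)[O-])c(F)c3)ccc12
A6 | alternative 3 | 9-trimethylsilyl asterelin A dimethyl ether | COc1cc2c3c(c1)oc1cc(cc([Si](C)(C)C)c13)CCc1ccc(OC)c(c1)Oc1ccc(cc1)CC2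
A7 | alternative 3 | triyne: 1-(ethynyloxy)-5-methoxy-3-(2-{4-[5-(but-3-yn-1-yl)-2-methoxyphenoxy]phenyl}ethyl)-2-[(trimethylsilyl)ethynyl]benzene | COc1cc(CCc2ccc(Oc3cc(CCC#C)ccc3OC)cc2)c(C#C[Si](C)(C)C)c(OC#C)c1
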